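The α‑methyl‑γ‑lactone (O1–C12–C11, germacranolide numbering) is annulated onto C6–C7 of an open‑chain (4Z,6E)‑diene. The 2‑bromopropanoate of the C3 allylic alcohol is a temporary tether: its radical closes 8‑endo on C7 (C7–C11), the allyl cation formed by radical–polar crossover is captured at C6 by the ester carbonyl oxygen (O1–C6), and hydrolysis of the bicyclic acyloxonium cleaves the tether bond O3–C12. The step exploits the (Z)‑C4=C5 bond, which holds the C3 oxygen cis to C6 and lets C3 control C7 and C6. Both carbinol centres (C3, C9) come from allylborations; metathesis at C1=C10 then closes the ten‑membered ring.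

Key step: step 9

Remark: atoms are numbered as in germacranolides (ring C1–C10, methyl C14 on C10 and C15 on C4, acetoxy groups on C3 and C9, lactone O1–C12(=O)–C11(C13) fused at C6–C7). The target is read as (3S,6S,7S,9R,11R) with Z C1=C10 and Z C4=C5. 2‑Bromopropanoyl bromide is used as the racemate, because its stereocentre becomes a radical.

Step 1
Reactants: 1 methacrolein (2‑methylprop‑2‑enal)
Product: 3 (3R)‑2‑methylhexa‑1,5‑dien‑3‑ol, via borinate ester 2 (not isolated)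
Conditions: (+)‑Ipc2B(allyl), Et2O, −78 °C; then NaOH, H2O2
Reagents that add atoms: (+)‑B‑allyldiisopinocampheylborane, C=CCB([C@H]1C[C@H]2C[C@@H]([C@@H]1C)C2(C)C)[C@H]1C[C@H]2C[C@@H]([C@@H]1C)C2(C)C
Why: Brown allylboration through a chair transition state; the (+)‑reagent (from (−)‑α‑pinene) delivers allyl to the Re face of the aldehyde and sets C9 as R.

Step 2
Reactants: 3 (3R)‑2‑methylhexa‑1,5‑dien‑3‑ol
Product: 4 tert‑butyl(dimethyl){[(3R)‑2‑methylhexa‑1,5‑dien‑3‑yl]oxy}silane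
Conditions: t‑BuMe2SiCl, imidazole, DMF, 25 °C
Reagents that add atoms: tert‑butyldimethylsilyl chloride, CC(C)(C)[Si](C)(C)Cl
Why: Standard silylation of a secondary allylic alcohol; the silyl ether should survive the base, hydride, oxidation and radical steps up to step 11.

Step 3
Reactants: 4 tert‑butyl(dimethyl){[(3R)‑2‑methylhexa‑1,5‑dien‑3‑yl]oxy}silane; 5 (E)‑but‑2‑enal (crotonaldehyde)
Product: 6 (2E,5R)‑5‑[(tert‑butyldimethylsilyl)oxy]‑6‑methylhepta‑2,6‑dienal
Conditions: second‑generation Hoveyda–Grubbs catalyst (cat.), CH2Cl2, 40 °C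
Reagents that add atoms: none
Why: Olefin cross‑metathesis of a terminal alkene with an enal is E‑selective, and the hindered 1,1‑disubstituted alkene next to the silyloxy group should stay out of the reaction.

Step 4
Reactants: 6 (2E,5R)‑5‑[(tert‑butyldimethylsilyl)oxy]‑6‑methylhepta‑2,6‑dienal; 7 methyl 2‑[bis(2,2,2‑trifluoroethoxy)phosphoryl]propanoate
Product: 8 methyl (2Z,4E,7R)‑7‑[(tert‑butyldimethylsilyl)oxy]‑2,8‑dimethylnona‑2,4,8‑trienoate
Conditions: KN(SiMe3)2, 18‑crown‑6, THF, −78 °C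
Reagents that add atoms: none
Why: Still–Gennari olefination; the trifluoroethyl phosphonate with a dissociated potassium counter‑ion eliminates under kinetic control to the (2Z)‑trisubstituted enoate, which fixes the Z C4=C5 geometry.

Step 5
Reactants: 8 methyl (2Z,4E,7R)‑7‑[(tert‑butyldimethylsilyl)oxy]‑2,8‑dimethylnona‑2,4,8‑trienoate
Product: 9 (2Z,4E,7R)‑7‑[(tert‑butyldimethylsilyl)oxy]‑2,8‑dimethylnona‑2,4,8‑trien‑1‑ol
Conditions: i‑Bu2AlH, CH2Cl2, −78 °C
Reagents that add atoms: none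
Why: Diisobutylaluminium hydride reduces the conjugated ester 1,2 to the allylic alcohol at low temperature without touching the silyl ether or the alkene geometry (ester reduction).

Step 6
Reactants: 9 (2Z,4E,7R)‑7‑[(tert‑butyldimethylsilyl)oxy]‑2,8‑dimethylnona‑2,4,8‑trien‑1‑ol
Product: 10 (2Z,4E,7R)‑7‑[(tert‑butyldimethylsilyl)oxy]‑2,8‑dimethylnona‑2,4,8‑trienal
Conditions: MnO2, CH2Cl2, 25 °C
Reagents that add atoms: none
Why: Manganese dioxide oxidises the allylic alcohol heterogeneously under neutral conditions, which should keep the sensitive (2Z) enal geometry (allylic oxidation).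

Step 7
Reactants: 10 (2Z,4E,7R)‑7‑[(tert‑butyldimethylsilyl)oxy]‑2,8‑dimethylnona‑2,4,8‑trienal
Product: 12 (4S,5Z,7E,10R)‑10‑[(tert‑butyldimethylsilyl)oxy]‑5,11‑dimethyldodeca‑1,5,7,11‑tetraen‑4‑ol, via borinate ester 11 (not isolated)
Conditions: (−)‑Ipc2B(allyl), Et2O, −78 °C; then NaOH, H2O2
Reagents that add atoms: (−)‑B‑allyldiisopinocampheylborane, C=CCB([C@@H]1C[C@@H]2C[C@H]([C@H]1C)C2(C)C)[C@@H]1C[C@@H]2C[C@H]([C@H]1C)C2(C)C
Why: Brown allylboration at −78 °C is reagent‑controlled, adds 1,2 to the enal on its Si face through a chair transition state and sets C3 as S, independent of the remote C9 centre.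

Step 8
Reactants: 12 (4S,5Z,7E,10R)‑10‑[(tert‑butyldimethylsilyl)oxy]‑5,11‑dimethyldodeca‑1,5,7,11‑tetraen‑4‑ol; 13 2‑bromopropanoyl bromide
Product: 14 (4S,5Z,7E,10R)‑10‑[(tert‑butyldimethylsilyl)oxy]‑5,11‑dimethyldodeca‑1,5,7,11‑tetraen‑4‑yl 2‑bromopropanoate (both epimers at the brominated carbon)
Conditions: pyridine, CH2Cl2, −20 °C
Reagents that add atoms: none
Why: Esterification of the secondary alcohol with the acid bromide under mild base installs the radical precursor and the tether in one step, with retention at C3.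

Step 9
Reactants: 14 (4S,5Z,7E,10R)‑10‑[(tert‑butyldimethylsilyl)oxy]‑5,11‑dimethyldodeca‑1,5,7,11‑tetraen‑4‑yl 2‑bromopropanoate
Product: 16 (4S,5S)‑4‑[(2R)‑2‑[(tert‑butyldimethylsilyl)oxy]‑3‑methylbut‑3‑en‑1‑yl]‑5‑[(1Z,3S)‑3‑hydroxy‑2‑methylhexa‑1,5‑dien‑1‑yl]‑3‑methyloxolan‑2‑one (both epimers at lactone C3, which is C11), via acyloxonium bromide 15 (not isolated)
Conditions: fac‑Ir(ppy)3 (ppy = 2‑phenylpyridinato, 1 mol %), 2,6‑lutidine, MeCN/H2O (10:1), 0.005 M, blue LEDs, 25 °C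
Reagents that add atoms: water, O
Why: Proposed new method: the excited iridium photocatalyst reduces the C–Br bond, the electrophilic α‑ester radical adds 8‑endo‑trig to the diene terminus C7 (C7–C11), the ring allyl radical is oxidised by the tetravalent iridium to the C4–C5–C6 allyl cation, the ester carbonyl oxygen closes the five‑membered ring on C6 (5‑exo‑trig, O1–C6) to acyloxonium 15, and water opens 15 to the γ‑lactone and frees the C3 hydroxyl, which cleaves the temporary O3–C12 bond. The closest known reactions are the photoredox carbolactonisation of alkenes with α‑bromo esters and water, in which the ester alkoxy group is lost, and the 8‑endo cyclisation of (alkoxycarbonyl)alkyl radicals, whose preferred Z‑ester rotamer reaches exactly this ring size. C7 is controlled by C3: allylic 1,3‑strain across the (Z)‑C4=C5 bond holds C3–H in the diene plane and puts O3 with its tether on one face, the cisoid diene needed for closure presents that face of C7 with C8 turned outward, and this should give 7S from 3S. C6 follows from delivery of O1 on the same face as C11 to the terminus derived from the E alkene (6S, trans lactone), while C11 is not controlled here and is set in step 10. The step needs attack at the diene and not 7‑endo at the allyl group, which the higher radical affinity of the diene and the preorganised Z‑alkene tether should secure. It also needs capture at C6 and not at C4, which the electron‑withdrawing acyloxy group on C3 and the less hindered secondary C6 should secure, so that the C4=C5 geometry is never broken.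

Step 10
Reactants: 16 (4S,5S)‑4‑[(2R)‑2‑[(tert‑butyldimethylsilyl)oxy]‑3‑methylbut‑3‑en‑1‑yl]‑5‑[(1Z,3S)‑3‑hydroxy‑2‑methylhexa‑1,5‑dien‑1‑yl]‑3‑methyloxolan‑2‑one (epimers at C11)
Product: 18 (3R,4S,5S)‑4‑[(2R)‑2‑[(tert‑butyldimethylsilyl)oxy]‑3‑methylbut‑3‑en‑1‑yl]‑5‑[(1Z,3S)‑3‑hydroxy‑2‑methylhexa‑1,5‑dien‑1‑yl]‑3‑methyloxolan‑2‑one, via dilithium enolate 17 (not isolated)
Conditions: LiN(i‑Pr)2 (2.5 equiv), THF, −78 °C; then 2,6‑di‑tert‑butyl‑4‑methylphenol, −78 °C; aqueous NH4Cl work‑up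
Reagents that add atoms: none
Why: Kinetic protonation of a lactone enolate: the bulky phenol should deliver the proton to the face opposite the adjacent C7 side chain, which places the C11 methyl cis to C8 (11R) against the thermodynamic preference, and both epimers of 16 converge on 18.

Step 11
Reactants: 18 (3R,4S,5S)‑4‑[(2R)‑2‑[(tert‑butyldimethylsilyl)oxy]‑3‑methylbut‑3‑en‑1‑yl]‑5‑[(1Z,3S)‑3‑hydroxy‑2‑methylhexa‑1,5‑dien‑1‑yl]‑3‑methyloxolan‑2‑one
Product: 19 (3R,4S,5S)‑5‑[(1Z,3S)‑3‑hydroxy‑2‑methylhexa‑1,5‑dien‑1‑yl]‑4‑[(2R)‑2‑hydroxy‑3‑methylbut‑3‑en‑1‑yl]‑3‑methyloxolan‑2‑one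
Conditions: Bu4NF, AcOH, THF, 0 to 25 °C
Reagents that add atoms: none
Why: Fluoride‑mediated silyl ether cleavage buffered with acetic acid should free the C9 hydroxyl without epimerising C11 or opening the lactone.

Step 12
Reactants: 19 (3R,4S,5S)‑5‑[(1Z,3S)‑3‑hydroxy‑2‑methylhexa‑1,5‑dien‑1‑yl]‑4‑[(2R)‑2‑hydroxy‑3‑methylbut‑3‑en‑1‑yl]‑3‑methyloxolan‑2‑one
Product: 20 (3S,5Z)‑6‑[(2S,3S,4R)‑3‑[(2R)‑2‑acetoxy‑3‑methylbut‑3‑en‑1‑yl]‑4‑methyl‑5‑oxooxolan‑2‑yl]‑5‑methylhexa‑1,5‑dien‑4‑yl acetate (diacetate of 19)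
Conditions: Ac2O, pyridine, 4‑dimethylaminopyridine (cat.), CH2Cl2, 25 °C
Reagents that add atoms: acetic anhydride, CC(=O)OC(C)=O
Why: Acylation under nucleophilic catalysis acetylates both secondary hydroxyls with retention at C3 and C9.

Step 13
Reactants: 20 diacetate of 19
Product: 21 (3R,3aS,5R,6Z,9S,10Z,11aS)‑3,6,10‑trimethyl‑2‑oxo‑2,3,3a,4,5,8,9,11a‑octahydrocyclodeca[b]furan‑5,9‑diyl diacetate (CNP0226482.4)
Conditions: second‑generation Grubbs catalyst (5 mol %), 1,4‑benzoquinone (10 mol %), toluene, 80 °C, 0.001 M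
Reagents that add atoms: none
Why: Ring‑closing metathesis joins the monosubstituted C1 alkene to the isopropenyl group with loss of ethene; in a ten‑membered ring that already holds a Z alkene and the trans‑fused lactone, the metallacyclobutane leading to the cis (Z) C1=C10 bond should be the less strained one, and high dilution suppresses oligomers.

Compound list
1 | methacrolein (2‑methylprop‑2‑enal) | CC(=C)C=O | starting material
2 | (3R)‑2‑methylhexa‑1,5‑dien‑3‑yl diisopinocampheylborinate | CC(=C)[C@H](OB([C@H]1C[C@H]2C[C@@H]([C@@H]1C)C2(C)C)[C@H]1C[C@H]2C[C@@H]([C@@H]1C)C2(C)C)CC=C | intermediate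
3 | (3R)‑2‑methylhexa‑1,5‑dien‑3‑ol | CC(=C)[C@H](O)CC=C | intermediate
4 | tert‑butyl(dimethyl){[(3R)‑2‑methylhexa‑1,5‑dien‑3‑yl]oxy}silane | CC(=C)[C@H](O[Si](C)(C)C(C)(C)C)CC=C | intermediate
5 | (E)‑but‑2‑enal (crotonaldehyde) | C/C=C/C=O | starting material
6 | (2E,5R)‑5‑[(tert‑butyldimethylsilyl)oxy]‑6‑methylhepta‑2,6‑dienal | CC(=C)[C@H](O[Si](C)(C)C(C)(C)C)C/C=C/C=O | intermediate
7 | methyl 2‑[bis(2,2,2‑trifluoroethoxy)phosphoryl]propanoate | COC(=O)C(C)P(=O)(OCC(F)(F)F)OCC(F)(F)F | starting material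
8 | methyl (2Z,4E,7R)‑7‑[(tert‑butyldimethylsilyl)oxy]‑2,8‑dimethylnona‑2,4,8‑trienoate | CC(=C)[C@H](O[Si](C)(C)C(C)(C)C)C/C=C/C=C(/C)C(=O)OC | intermediate
9 | (2Z,4E,7R)‑7‑[(tert‑butyldimethylsilyl)oxy]‑2,8‑dimethylnona‑2,4,8‑trien‑1‑ol | CC(=C)[C@H](O[Si](C)(C)C(C)(C)C)C/C=C/C=C(/C)CO | intermediate
10 | (2Z,4E,7R)‑7‑[(tert‑butyldimethylsilyl)oxy]‑2,8‑dimethylnona‑2,4,8‑trienal | CC(=C)[C@H](O[Si](C)(C)C(C)(C)C)C/C=C/C=C(/C)C=O | intermediate
11 | (4S,5Z,7E,10R)‑10‑[(tert‑butyldimethylsilyl)oxy]‑5,11‑dimethyldodeca‑1,5,7,11‑tetraen‑4‑yl diisopinocampheylborinate | CC(=C)[C@H](O[Si](C)(C)C(C)(C)C)C/C=C/C=C(/C)[C@@H](OB([C@@H]1C[C@@H]2C[C@H]([C@H]1C)C2(C)C)[C@@H]1C[C@@H]2C[C@H]([C@H]1C)C2(C)C)CC=C | intermediate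
12 | (4S,5Z,7E,10R)‑10‑[(tert‑butyldimethylsilyl)oxy]‑5,11‑dimethyldodeca‑1,5,7,11‑tetraen‑4‑ol | CC(=C)[C@H](O[Si](C)(C)C(C)(C)C)C/C=C/C=C(/C)[C@@H](O)CC=C | intermediate
13 | 2‑bromopropanoyl bromide (racemic) | CC(Br)C(=O)Br | starting material
14 | (4S,5Z,7E,10R)‑10‑[(tert‑butyldimethylsilyl)oxy]‑5,11‑dimethyldodeca‑1,5,7,11‑tetraen‑4‑yl 2‑bromopropanoate (epimers at CHBr) | CC(=C)[C@H](O[Si](C)(C)C(C)(C)C)C/C=C/C=C(/C)[C@@H](OC(=O)C(C)Br)CC=C | intermediate
15 | bicyclic acyloxonium bromide (O1 bonded to C6 and C12, O3 to C3 and C12; C11 epimers) | C=CC[C@@H]1OC2=[O+][C@H](/C=C\1C)[C@@H](C[C@@H](O[Si](C)(C)C(C)(C)C)C(C)=C)C2C.[Br-] | intermediate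
16 | (4S,5S)‑4‑[(2R)‑2‑[(tert‑butyldimethylsilyl)oxy]‑3‑methylbut‑3‑en‑1‑yl]‑5‑[(1Z,3S)‑3‑hydroxy‑2‑methylhexa‑1,5‑dien‑1‑yl]‑3‑methyloxolan‑2‑one (C11 epimers) | CC(=C)[C@H](O[Si](C)(C)C(C)(C)C)C[C@@H]1[C@@H](/C=C(/C)[C@@H](O)CC=C)OC(=O)C1C | intermediate
17 | dilithium alkoxide enolate of 16 | CC(=C)[C@H](O[Si](C)(C)C(C)(C)C)C[C@@H]1[C@@H](/C=C(/C)[C@@H]([O-])CC=C)OC([O-])=C1C.[Li+].[Li+] | intermediate
18 | (3R,4S,5S)‑4‑[(2R)‑2‑[(tert‑butyldimethylsilyl)oxy]‑3‑methylbut‑3‑en‑1‑yl]‑5‑[(1Z,3S)‑3‑hydroxy‑2‑methylhexa‑1,5‑dien‑1‑yl]‑3‑methyloxolan‑2‑one | CC(=C)[C@H](O[Si](C)(C)C(C)(C)C)C[C@@H]1[C@@H](/C=C(/C)[C@@H](O)CC=C)OC(=O)[C@@H]1C | intermediate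
19 | (3R,4S,5S)‑5‑[(1Z,3S)‑3‑hydroxy‑2‑methylhexa‑1,5‑dien‑1‑yl]‑4‑[(2R)‑2‑hydroxy‑3‑methylbut‑3‑en‑1‑yl]‑3‑methyloxolan‑2‑one | CC(=C)[C@H](O)C[C@@H]1[C@@H](/C=C(/C)[C@@H](O)CC=C)OC(=O)[C@@H]1C | intermediate
20 | diacetate of 19 | CC(=C)[C@H](OC(C)=O)C[C@@H]1[C@@H](/C=C(/C)[C@@H](OC(C)=O)CC=C)OC(=O)[C@@H]1C | intermediate
21 | (3R,3aS,5R,6Z,9S,10Z,11aS)‑3,6,10‑trimethyl‑2‑oxo‑2,3,3a,4,5,8,9,11a‑octahydrocyclodeca[b]furan‑5,9‑diyl diacetate (CNP0226482.4) | CC(=O)O[C@H]1C/C=C(/C)[C@H](OC(C)=O)C[C@@H]2[C@@H](/C=C\1C)OC(=O)[C@@H]2C | target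

Total step count: 13. Longest linear sequence: 13 steps (from methacrolein 1).

Steps most likely to fail

Step 9 (proposed new method). What may go wrong is a loss of site control and of geometry. The radical may close 7‑endo on the allyl group or abstract an allylic hydrogen. The allyl cation may be captured at C4 by the carbonyl oxygen, water or bromide, which would also erase the Z C4=C5 geometry. Triplet sensitisation may isomerise the diene. The fallback gives up the tether and uses the known intermolecular reaction. It sets out from alcohol 12, whose C3 hydroxyl is capped (Et3SiCl, imidazole) as the triethylsilyl ether F1. Photoredox carbolactonisation of the diene of F1 with ethyl 2‑bromopropanoate and water (fac‑Ir(ppy)3, blue LEDs, MeCN/H2O) should then give the silyl‑protected trans lactone F2 together with its C6/C7 diastereomers, which are separated by chromatography. Cleavage of the triethylsilyl ether (pyridinium p‑toluenesulfonate, MeOH) returns to 16.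

Step 13. What may go wrong is oligomerisation by intermolecular metathesis, closure to the E‑configured C1=C10 alkene, or failure of the ruthenium carbene to engage the hindered isopropenyl group next to the acetate. The fallback moves the ring closure in front of the acetylation and changes the substrate. It sets out from diol 19, whose free allylic C9 hydroxyl should assist loading of the catalyst on the isopropenyl group and change the conformational bias of the chain. Ring‑closing metathesis at high dilution should give the macrocyclic diol F3, and diacetylation (Ac2O, pyridine, 4‑dimethylaminopyridine) comes back to the route at 21.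

Step 10. What may go wrong is poor facial discrimination in the protonation, or proton exchange that drifts toward the more stable C11 epimer. The fallback replaces the proton by a hydrogen atom and sets out from 16. Its dilithium enolate is brominated (CBr4, −78 °C) to the α‑bromo lactone F4. Reduction with Bu3SnH and Et3B/air at −78 °C should deliver the hydrogen atom to the α‑lactone radical on the face opposite the C7 side chain, the usual course for cyclic radicals, and returns to 18.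

Further compounds
F1 | step 9 | tert‑butyl(dimethyl){[(3R,5E,7Z,9S)‑2,8‑dimethyl‑9‑[(triethylsilyl)oxy]dodeca‑1,5,7,11‑tetraen‑3‑yl]oxy}silane (triethylsilyl ether of 12) | CC(=C)[C@H](O[Si](C)(C)C(C)(C)C)C/C=C/C=C(/C)[C@@H](O[Si](CC)(CC)CC)CC=C
F2 | step 9 | (4S,5S)‑4‑[(2R)‑2‑[(tert‑butyldimethylsilyl)oxy]‑3‑methylbut‑3‑en‑1‑yl]‑3‑methyl‑5‑[(1Z,3S)‑2‑methyl‑3‑[(triethylsilyl)oxy]hexa‑1,5‑dien‑1‑yl]oxolan‑2‑one (C11 epimers) | CC(=C)[C@H](O[Si](C)(C)C(C)(C)C)C[C@@H]1[C@@H](/C=C(/C)[C@@H](O[Si](CC)(CC)CC)CC=C)OC(=O)C1C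
F3 | step 13 | (3R,3aS,5R,6Z,9S,10Z,11aS)‑5,9‑dihydroxy‑3,6,10‑trimethyl‑3a,4,5,8,9,11a‑hexahydrocyclodeca[b]furan‑2(3H)‑one | O[C@H]1C/C=C(/C)[C@H](O)C[C@@H]2[C@@H](/C=C\1C)OC(=O)[C@@H]2C
F4 | step 10 | (4R,5R)‑3‑bromo‑4‑[(2R)‑2‑[(tert‑butyldimethylsilyl)oxy]‑3‑methylbut‑3‑en‑1‑yl]‑5‑[(1Z,3S)‑3‑hydroxy‑2‑methylhexa‑1,5‑dien‑1‑yl]‑3‑methyloxolan‑2‑one (epimers at the brominated carbon) | CC(=C)[C@H](O[Si](C)(C)C(C)(C)C)C[C@@H]1[C@@H](/C=C(/C)[C@@H](O)CC=C)OC(=O)C1(C)Br
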